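## Retrosynthetic overview
1. Target 13 ⇒ diyne 12. Both Z-alkenes come from one final double syn-semihydrogenation.
2. 12 ⇒ thiazolylmethyl chloride 10 + pent-1-en-4-yne 11 (Cu sp3–sp coupling). 10 ⇒ (S)-epoxide 5 + lithiated enyne carbamate 9, which is made in 3 steps from but-3-ynylamine.
3. 5 ⇒ hydroxy diester 3 by global ester reduction, then one-pot chloride and oxirane formation. The carbinol C–O bond is never broken.
4. Key bond: 3 ⇒ 1 + 2. The thiazole C2–C(quaternary) bond is made by a decatungstate photoelectrochemical C–H/C–H coupling at the isopropyl C–H of L-valine-derived hydroxy ester 1.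
5. Rings: the thiazole is bought intact. The only ring made is the transient oxirane (step 3), which is opened in step 7.

Assumption: 1, 2, 6 and 11 are taken as catalogue compounds (1 is the methyl ester of the L-valine-derived hydroxy acid). The target carbinol is (R) and both 1,2-disubstituted alkenes are Z, as drawn.

## Route

**Step 1**
Reactants: 1 methyl (2S)-2-hydroxy-3-methylbutanoate (5 equiv, excess recovered by distillation); 2 methyl 1,3-thiazole-4-carboxylate (1 equiv)
Product: 3 methyl 2-[(3S)-3-hydroxy-4-methoxy-2-methyl-4-oxobutan-2-yl]-1,3-thiazole-4-carboxylate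
Conditions: 1, TFAA (1 equiv per 1), MeCN, 0 °C→rt, 30 min (in-situ O-trifluoroacetate); then 2, TfOH (1.1 equiv), (n-Bu4N)4W10O32 (5 mol %), LiNTf2 (0.1 M), 390 nm LEDs, graphite felt(+)/Pt(–), undivided cell, 3 mA (2.2–2.5 F/mol), N2, 25 °C; NaHCO3/MeOH work-up
Reagents that add atoms: none (the CF3CO mask is lost on work-up)
Why: Proposed new method: excited decatungstate is a bulky, strongly electrophilic H-abstractor, so on the masked ester it should take only the single isopropyl tertiary C–H (the carbinol C–H is polarity-mismatched between CO2Me and OCOCF3 and shielded, and all other C–H bonds are primary); the nucleophilic tertiary radical then adds to C2 of protonated 2 (C5 is blocked by the ester), the adduct radical and the reduced polyoxotungstate are re-oxidised at the anode while H+ gives H2 at Pt, and the stereocentre is only a spectator β to the radical, so the purchased (S) configuration is retained; the closest known reaction types are decatungstate photo(electro)catalytic cross-dehydrogenative Minisci coupling of benzothiazoles and azines with simple alkanes, ethers and amides, and decatungstate β-C–H fluorination of valine, neither yet shown for the β-C–H of an α-hydroxy ester, for a monocyclic thiazole ester, or for building a quaternary carbon next to a stereocentre.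

**Step 2**
Reactants: 3
Product: 4 (2S)-3-[4-(hydroxymethyl)-1,3-thiazol-2-yl]-3-methylbutane-1,2-diol
Conditions: LiAlH4 (3 equiv), THF, 0 °C→rt; Rochelle salt work-up
Reagents that add atoms: none
Why: LiAlH4 ester reduction converts both esters to CH2OH, leaves the thiazole alone and touches no bond at the stereocentre, so it stays (S).

**Step 3**
Reactants: 4
Product: 5 4-(chloromethyl)-2-{2-[(2S)-oxiran-2-yl]propan-2-yl}-1,3-thiazole
Conditions: MsCl (2.2 equiv), Et3N (3 equiv), CH2Cl2, –20 °C, 20 min; then n-Bu4NCl (2 equiv), 2 M aq NaOH, 0 °C→rt, 1 h (one pot, kept cold and closed at once to avoid N-alkylation of the thiazole)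
Reagents that add atoms: chloride from tetrabutylammonium chloride, CCCC[N+](CCCC)(CCCC)CCCC.[Cl-], and from methanesulfonyl chloride, CS(=O)(=O)Cl
Why: Only the two primary OH groups are mesylated because the neopentyl secondary OH is too hindered; chloride then displaces the heterobenzylic mesylate (SN2) and the secondary alkoxide closes on CH2OMs (Williamson 3-exo-tet), so the C–O bond at the stereocentre is retained and the (S)-epoxide results.

**Step 4**
Reactants: 6 but-3-yn-1-amine hydrochloride
Product: 7 methyl N-(but-3-yn-1-yl)carbamate
Conditions: ClCO2Me, aq NaHCO3/CH2Cl2, 0 °C→rt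
Reagents that add atoms: methyl chloroformate, COC(=O)Cl
Why: Schotten–Baumann N-acylation of a primary amine.

**Step 5**
Reactants: 7
Product: 8 methyl N-(3-bromobut-3-en-1-yl)carbamate
Conditions: B-Br-9-BBN (2.2 equiv), CH2Cl2, 0 °C; AcOH, 0 °C; then NaOH/H2O2
Reagents that add atoms: B-bromo-9-borabicyclo[3.3.1]nonane, BrB1C2CCCC1CCC2
Why: Syn-bromoboration of the terminal alkyne puts Br on the internal carbon, and protodeboronation then gives the 2-bromo-1-alkene (haloboration–protonolysis).

**Step 6**
Reactants: 8
Product: 9 methyl N-(3-methylidenepent-4-yn-1-yl)carbamate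
Conditions: HC≡CMgBr (3 equiv), ZnBr2 (3 equiv), THF, 0 °C; then 8, Pd(PPh3)4 (5 mol %), rt→40 °C
Reagents that add atoms: ethynylmagnesium bromide, C#C[Mg]Br
Why: Negishi alkynylation of an alkenyl bromide with ethynylzinc bromide gives the terminal 1,3-enyne directly, and the excess organozinc absorbs the carbamate N–H.

**Step 7**
Reactants: 5; 9 (2 equiv)
Product: 10 methyl N-[(7R)-8-[4-(chloromethyl)-1,3-thiazol-2-yl]-7-hydroxy-8-methyl-3-methylidenenon-4-yn-1-yl]carbamate
Conditions: 9, n-BuLi (4 equiv), THF, –78 °C; BF3·OEt2 (3 equiv); then 5, –78 °C, 1 h; NH4Cl quench at –78 °C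
Reagents that add atoms: none beyond reactant 9 (C#CC(=C)CCNC(=O)OC)
Why: Yamaguchi–Hirao BF3-assisted alkynylation attacks the unhindered epoxide CH2 far faster at –78 °C than a lithium acetylide can displace the CH2Cl; the stereocentre is untouched, and its descriptor changes S→R only because the CIP ranking changes.

**Step 8**
Reactants: 10; 11 pent-1-en-4-yne (3 equiv)
Product: 12 methyl N-[(7R)-8-[4-(hex-5-en-2-yn-1-yl)-1,3-thiazol-2-yl]-7-hydroxy-8-methyl-3-methylidenenon-4-yn-1-yl]carbamate
Conditions: CuI (1 equiv), NaI (1 equiv), K2CO3 (1.5 equiv), DMF, rt, 16 h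
Reagents that add atoms: none beyond reactant 11 (C=CCC#C)
Why: In-situ Finkelstein exchange followed by SN2 of the copper acetylide on the heterobenzylic halide (the Cu/NaI/K2CO3 skipped-enyne coupling) is mild enough for the free OH, the N–H and the base-sensitive 1,4-enyne.

**Step 9**
Reactants: 12
Product: 13 mycothiazole as drawn, methyl N-[(4Z,7R)-8-{4-[(2Z)-hexa-2,5-dien-1-yl]-1,3-thiazol-2-yl}-7-hydroxy-8-methyl-3-methylidenenon-4-en-1-yl]carbamate
Conditions: H2 (1 atm, stopped at 2.0 equiv uptake), Lindlar catalyst (Pd/CaCO3–Pb), quinoline, EtOAc, 0 °C→rt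
Reagents that add atoms: none
Why: Lindlar syn-semihydrogenation converts both internal alkynes to Z-alkenes, because alkynes bind the poisoned Pd much more strongly than the vinyl and 1,1-disubstituted alkenes; the stereocentre is unaffected.

## Compound list
1 | methyl (2S)-2-hydroxy-3-methylbutanoate | COC(=O)[C@@H](O)C(C)C | starting material
2 | methyl 1,3-thiazole-4-carboxylate | COC(=O)c1cscn1 | starting material
3 | methyl 2-[(3S)-3-hydroxy-4-methoxy-2-methyl-4-oxobutan-2-yl]-1,3-thiazole-4-carboxylate | COC(=O)c1csc(C(C)(C)[C@H](O)C(=O)OC)n1 | intermediate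
4 | (2S)-3-[4-(hydroxymethyl)-1,3-thiazol-2-yl]-3-methylbutane-1,2-diol | OCc1csc(C(C)(C)[C@H](O)CO)n1 | intermediate
5 | 4-(chloromethyl)-2-{2-[(2S)-oxiran-2-yl]propan-2-yl}-1,3-thiazole | ClCc1csc(C(C)(C)[C@H]2CO2)n1 | intermediate
6 | but-3-yn-1-amine hydrochloride | C#CCCN.Cl | starting material
7 | methyl N-(but-3-yn-1-yl)carbamate | C#CCCNC(=O)OC | intermediate
8 | methyl N-(3-bromobut-3-en-1-yl)carbamate | C=C(Br)CCNC(=O)OC | intermediate
9 | methyl N-(3-methylidenepent-4-yn-1-yl)carbamate | C#CC(=C)CCNC(=O)OC | intermediate
10 | methyl N-[(7R)-8-[4-(chloromethyl)thiazol-2-yl]-7-hydroxy-8-methyl-3-methylidenenon-4-yn-1-yl]carbamate | ClCc1csc(C(C)(C)[C@H](O)CC#CC(=C)CCNC(=O)OC)n1 | intermediate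
11 | pent-1-en-4-yne | C=CCC#C | starting material
12 | methyl N-[(7R)-8-[4-(hex-5-en-2-yn-1-yl)thiazol-2-yl]-7-hydroxy-8-methyl-3-methylidenenon-4-yn-1-yl]carbamate | C=CCC#CCc1csc(C(C)(C)[C@H](O)CC#CC(=C)CCNC(=O)OC)n1 | intermediate
13 | mycothiazole, (R), Z,Z | C=CC/C=C\Cc1csc(C(C)(C)[C@H](O)C/C=C\C(=C)CCNC(=O)OC)n1 | target

## Step count
- **Total steps:** 9
- **Longest linear sequence:** 6 (1→3→4→5→10→12→13). The branch 6→7→8→9→10→12→13 is also 6.

## Three steps most likely to fail
1. **Step 1 (proposed new C–H/C–H coupling).**
   - Risks:
     - Hydrogen abstraction may be slow at a tertiary C–H that is β to two withdrawing groups.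
     - OCH3 abstraction or a 1,2-acyloxy shift may compete.
     - Thiazole 2 is only weakly basic.
   - The step sits first, on commodity materials, so a modest yield is tolerable.
   - Fallback (known chemistry, about +3 steps):
     - Treat methyl (R)-2,2-dimethyl-1,3-dioxolane-4-carboxylate (D-mannitol pool) with MeMgBr to give the tertiary alcohol, and convert it to the cesium tert-alkyl oxalate.
     - Run the established visible-light photoredox/persulfate oxalate Minisci reaction with 2.
     - Aqueous acid and then LiAlH4 converge on the same (S)-triol 4.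
2. **Step 9 (double Lindlar reduction).**
   - Risks: over-reduction of the vinyl group or the diene, unequal rates for the two alkynes, and partial catalyst poisoning by sulfur.
   - Fallback: set the alkene geometry by olefination and cross-coupling instead of hydrogenation.
     - Right arm: aldehyde homologue, then Stork–Zhao Z-iodo-olefination, then Stille coupling with methyl (3-tributylstannylbut-3-enyl)carbamate.
     - Left arm: Z-selective Wittig reaction of the thiazol-4-ylacetaldehyde with the but-3-enyltriphenylphosphonium ylide.
3. **Step 7 (dianion/BF3 epoxide opening beside a CH2Cl and a Lewis-basic thiazole; this also depends on the one-pot step 3).**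
   - Risks: BF3 may be sequestered by the thiazole nitrogen, the CH2Cl may be alkylated, and the yield of 5 may be low.
   - Fallback (+2 steps): change the handle and the order of events.
     - Bu2SnO-catalysed monotosylation of the 1,2-diol of 4, then base, gives the epoxide with a free thiazolyl-CH2OH.
     - Open it with lithium acetylide·EDA, then carry out a Sonogashira coupling with bromide 8.
     - Only then use MsCl/LiCl to make the chloride and perform the Cu coupling of step 8.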